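**Plan**
- Cuts: (a) the C8–C(=O) aryl–acyl bond; (b) C1′–C6′ and C2′–C3′ of the side ring, after tying the C7′ oxygen to the acyl carbon as a lactone; (c) the C6–prenyl bond (O5→C6 Claisen) and the pyranone ring (Pechmann).
- Enabling feature (side ring: C1′ bears the aroyl group, C1′=C2′, C5′ bears CH3, C6′ bears the carbinol C7′): the aroyl carbon, C1′, C6′, C7′ and the carbinol oxygen are a masked five-membered lactone fused to the six-membered ring, and the C5′ methyl is cis to C7′. Closing that lactone makes the side ring the adduct of a C3′–C6′ diene and an ester-tethered alkyne.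
- Forward: ethyl (S)-lactate → (S,E)-dienol → propynoate → intramolecular [4+2], which closes the carbocycle and the γ-lactone together → hydrogenation of C4′=C5′. Separately, phloroglucinol → coumarin → 8-iodo-6-prenyl arene. The arylmagnesium opens the lactone to the ketone, then the MOM group is removed.
- Stereochemistry: C7′ comes from the lactate; C6′ from the cycloaddition (allylic 1,3-strain between the C5′ methyl and C7′); C5′ from hydrogenation anti to C7′.

Key step: step 7

Remark: the open γ-hydroxy enone form of 21 and 22 is taken to be favoured over the cyclic hemiketal, as the target is drawn (enone conjugation and, in 22, the phenol–ketone hydrogen bond).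

Step 1
Reactants: 1 ethyl (2S)-2-hydroxypropanoate (ethyl (S)-lactate)
Product: 2 ethyl (2S)-2-[(tert-butyldimethylsilyl)oxy]propanoate
Conditions: TBSCl, imidazole, DMF, 0 → 25 °C
Reagents that add atoms: tert-butyldimethylsilyl chloride, CC(C)(C)[Si](C)(C)Cl
Why: Imidazole-promoted silyl ether formation masks the hydroxyl for the ester reduction and leaves the stereocentre untouched.

Step 2
Reactants: 2 ethyl (2S)-2-[(tert-butyldimethylsilyl)oxy]propanoate
Product: 3 (2S)-2-[(tert-butyldimethylsilyl)oxy]propanal
Conditions: i-Bu2AlH (1.05 equiv), CH2Cl2, −78 °C; aq. potassium sodium tartrate; used crude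
Reagents that add atoms: none
Why: Partial ester reduction with i-Bu2AlH stops at the aluminium hemiacetal at −78 °C, and the α-silyloxy aldehyde released on work-up should keep its configuration if kept cold and used at once.

Step 3
Reactants: 3 (2S)-2-[(tert-butyldimethylsilyl)oxy]propanal
Product: 4 (2E,4S)-4-[(tert-butyldimethylsilyl)oxy]-2-methylpent-2-enal
Conditions: Ph3P=C(CH3)CHO, PhMe, 80 °C
Reagents that add atoms: 2-(triphenylphosphoranylidene)propanal, CC(C=O)=P(c1ccccc1)(c1ccccc1)c1ccccc1
Why: Wittig olefination with the stabilised α-formyl ylide should give the (E)-trisubstituted enal, with the methyl cis to the carbinol carbon, under neutral conditions that do not epimerise C7′.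

Step 4
Reactants: 4 (2E,4S)-4-[(tert-butyldimethylsilyl)oxy]-2-methylpent-2-enal
Product: 5 tert-butyldimethyl{[(2S,3E)-4-methylhexa-3,5-dien-2-yl]oxy}silane
Conditions: Ph3PCH3Br, KOtBu, THF, 0 °C
Reagents that add atoms: methyltriphenylphosphonium bromide, C[P+](c1ccccc1)(c1ccccc1)c1ccccc1.[Br-]
Why: Wittig methylenation of the enal by the non-stabilised ylide adds the terminal vinyl group by fast 1,2-addition and leaves the (E)-alkene and the allylic silyl ether intact.

Step 5
Reactants: 5 tert-butyldimethyl{[(2S,3E)-4-methylhexa-3,5-dien-2-yl]oxy}silane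
Product: 6 (2S,3E)-4-methylhexa-3,5-dien-2-ol
Conditions: Bu4NF, THF, 0 → 25 °C; volatile product kept in solution
Reagents that add atoms: none
Why: Fluoride-induced desilylation frees the secondary dienyl alcohol without acid, so the pentadienyl carbinol should not ionise.

Step 6
Reactants: 6 (2S,3E)-4-methylhexa-3,5-dien-2-ol; 7 prop-2-ynoic acid (propiolic acid)
Product: 8 (2S,3E)-4-methylhexa-3,5-dien-2-yl prop-2-ynoate
Conditions: N,N′-dicyclohexylcarbodiimide (DCC), DMAP (5 mol %), CH2Cl2, −20 → 0 °C
Reagents that add atoms: none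
Why: Steglich esterification acylates the alcohol with retention at C7′; low temperature and little DMAP limit amine addition to the ynoate.

Step 7
Reactants: 8 (2S,3E)-4-methylhexa-3,5-dien-2-yl prop-2-ynoate
Product: 9 (3S,3aR)-3,4-dimethyl-3a,6-dihydro-2-benzofuran-1(3H)-one
Conditions: degassed PhMe (0.01 M), BHT (10 mol %), 120 °C, sealed vessel, argon
Reagents that add atoms: none
Why: This is a thermal, concerted [4+2] cycloaddition in which the ynoate is the 2π partner and C3′=C4′–C5′=C6′ the s-cis diene, forming C1′–C6′ and C2′–C3′ in one event; the closest known reaction type is the ester-tethered intramolecular Diels–Alder reaction of pentadienyl propynoates and acrylates. The carbocycle closes as the six-membered cycloaddition ring (a cyclohexa-1,4-diene), and the lactone closes as the five-membered ring fused across C1′–C6′, because the three-atom tether C7′–O–C(=O) can only bring the carbonyl-bearing alkyne carbon to C6′, which also fixes the regiochemistry. The one new stereocentre, C6′, is set by C7′: allylic 1,3-strain with the cis C5′ methyl should hold the C7′ hydrogen in the diene plane, so the ester oxygen and the alkyne sit on one face and the C7′ methyl on the other, and the (S)-carbinol should give (R)-C6′. An alkyne has no endo/exo issue, so facial selectivity is the only selectivity required. High dilution, BHT and exclusion of air are meant to suppress oligomerisation of the ynoate and loss of H2 from the 1,4-diene, which is carried into step 8 without storage.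

Step 8
Reactants: 9 (3S,3aR)-3,4-dimethyl-3a,6-dihydro-2-benzofuran-1(3H)-one
Product: 10 (3S,3aR,4R)-3,4-dimethyl-3a,4,5,6-tetrahydro-2-benzofuran-1(3H)-one
Conditions: [Ir(cod)(PCy3)(py)]PF6 (5 mol %), H2 (1 atm), CH2Cl2, 0 → 25 °C
Reagents that add atoms: none
Why: Homogeneous hydrogenation with Crabtree's cationic iridium catalyst should take the electron-rich trisubstituted C4′=C5′ alkene well before the electron-poor conjugated C1′=C2′ alkene, and with no ligating group in reach it should add H2 syn from the face carrying only the C6′ hydrogen, anti to C7′, setting C5′ as R with the methyl cis to C7′.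

Step 9
Reactants: 11 phloroglucinol (benzene-1,3,5-triol); 12 ethyl 2-methyl-3-oxobutanoate
Product: 13 5,7-dihydroxy-3,4-dimethyl-2H-chromen-2-one
Conditions: conc. H2SO4, 0 → 25 °C
Reagents that add atoms: none
Why: Pechmann condensation (transesterification, ring-closing hydroxyalkylation, dehydration) can give only one coumarin because of the threefold symmetry of phloroglucinol.

Step 10
Reactants: 13 5,7-dihydroxy-3,4-dimethyl-2H-chromen-2-one
Product: 14 5-hydroxy-7-(methoxymethoxy)-3,4-dimethyl-2H-chromen-2-one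
Conditions: MOMCl (1.05 equiv), i-Pr2NEt, CH2Cl2–DMF, 0 °C
Reagents that add atoms: chloromethyl methyl ether, COCCl
Why: Williamson-type O-alkylation should go to the 7-hydroxyl, which is the more acidic (para to the enoate-bearing ring carbon) and the less hindered, the 5-hydroxyl being crowded by the peri C4 methyl.

Step 11
Reactants: 14 5-hydroxy-7-(methoxymethoxy)-3,4-dimethyl-2H-chromen-2-one
Product: 15 7-(methoxymethoxy)-3,4-dimethyl-5-[(2-methylbut-3-en-2-yl)oxy]-2H-chromen-2-one
Conditions: Pd(PPh3)4 (5 mol %), tert-butyl 2-methylbut-3-en-2-yl carbonate, THF, 0 → 25 °C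
Reagents that add atoms: tert-butyl 2-methylbut-3-en-2-yl carbonate, C=CC(C)(C)OC(=O)OC(C)(C)C
Why: Tsuji–Trost O-allylation: zerovalent palladium ionises the tertiary carbonate, releasing CO2 and tert-butoxide, which deprotonates the phenol, and the phenoxide should attack the more substituted terminus of the 1,1-dimethyl-π-allyl complex under kinetic control to give the tertiary aryl ether.

Step 12
Reactants: 15 7-(methoxymethoxy)-3,4-dimethyl-5-[(2-methylbut-3-en-2-yl)oxy]-2H-chromen-2-one
Product: 16 8-iodo-7-(methoxymethoxy)-3,4-dimethyl-5-[(2-methylbut-3-en-2-yl)oxy]-2H-chromen-2-one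
Conditions: N-iodosuccinimide (1.05 equiv), DMF, 0 °C, dark
Reagents that add atoms: N-iodosuccinimide, O=C1CCC(=O)N1I
Why: Electrophilic aromatic iodination should go to C8 (para to O5, between O7 and the ring oxygen) because C6 is walled in by the tertiary ether, and the neutral N-iodoimide at 0 °C should neither add to the monosubstituted alkene nor ionise the tertiary ether.

Step 13
Reactants: 16 8-iodo-7-(methoxymethoxy)-3,4-dimethyl-5-[(2-methylbut-3-en-2-yl)oxy]-2H-chromen-2-one
Product: 18 5-hydroxy-8-iodo-7-(methoxymethoxy)-3,4-dimethyl-6-(3-methylbut-2-en-1-yl)-2H-chromen-2-one, via ortho-dienone 17 (not isolated)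
Conditions: m-xylene, 130 °C, argon
Reagents that add atoms: none
Why: Aromatic Claisen rearrangement ([3,3]-sigmatropic shift, then tautomerisation of the dienone) can only go to C6, the one ortho position bearing hydrogen, and the allyl inversion turns the tertiary ether into the 3-methylbut-2-enyl chain.

Step 14
Reactants: 18 5-hydroxy-8-iodo-7-(methoxymethoxy)-3,4-dimethyl-6-(3-methylbut-2-en-1-yl)-2H-chromen-2-one
Product: 19 8-iodo-5-methoxy-7-(methoxymethoxy)-3,4-dimethyl-6-(3-methylbut-2-en-1-yl)-2H-chromen-2-one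
Conditions: MeI, K2CO3, DMF, 25 °C
Reagents that add atoms: iodomethane, CI
Why: Williamson O-methylation of the phenoxide; the aryl iodide, MOM ether and alkene are inert to carbonate base.

Step 15
Reactants: 19 8-iodo-5-methoxy-7-(methoxymethoxy)-3,4-dimethyl-6-(3-methylbut-2-en-1-yl)-2H-chromen-2-one; 10 (3S,3aR,4R)-3,4-dimethyl-3a,4,5,6-tetrahydro-2-benzofuran-1(3H)-one
Product: 21 8-{[(5R,6R)-6-[(1S)-1-hydroxyethyl]-5-methylcyclohex-1-en-1-yl]carbonyl}-5-methoxy-7-(methoxymethoxy)-3,4-dimethyl-6-(3-methylbut-2-en-1-yl)-2H-chromen-2-one, via arylmagnesium chloride 20 (not isolated)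
Conditions: 19 (1.3 equiv), i-PrMgCl·LiCl, THF, −40 °C; then 10, −40 → −10 °C; aq. NH4Cl
Reagents that add atoms: none
Why: Iodine–magnesium exchange with the LiCl-complexed Grignard reagent at −40 °C tolerates ester-type carbonyls such as the coumarin lactone, and 1,2-addition of the MOM-chelated arylmagnesium to the γ-lactone should stop at the ketone because the magnesium lactolate persists in the cold and a di-ortho-substituted aryl ketone resists a second addition; no stereocentre is touched.

Step 16
Reactants: 21 8-{[(5R,6R)-6-[(1S)-1-hydroxyethyl]-5-methylcyclohex-1-en-1-yl]carbonyl}-5-methoxy-7-(methoxymethoxy)-3,4-dimethyl-6-(3-methylbut-2-en-1-yl)-2H-chromen-2-one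
Product: 22 7-hydroxy-8-{[(5R,6R)-6-[(1S)-1-hydroxyethyl]-5-methylcyclohex-1-en-1-yl]carbonyl}-5-methoxy-3,4-dimethyl-6-(3-methylbut-2-en-1-yl)-2H-chromen-2-one
Conditions: 2 M aq. HCl, THF, 25 °C
Reagents that add atoms: none
Why: Acid-catalysed acetal hydrolysis should cleave the MOM ether next to the aryl ketone under mild aqueous acid at room temperature, conditions under which ortho-prenyl phenols and the hydroxy enone are expected to persist.

**Compound list**
1 | ethyl (2S)-2-hydroxypropanoate (ethyl (S)-lactate) | C[C@H](O)C(=O)OCC | starting material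
2 | ethyl (2S)-2-[(tert-butyldimethylsilyl)oxy]propanoate | C[C@H](O[Si](C)(C)C(C)(C)C)C(=O)OCC | intermediate
3 | (2S)-2-[(tert-butyldimethylsilyl)oxy]propanal | C[C@H](O[Si](C)(C)C(C)(C)C)C=O | intermediate
4 | (2E,4S)-4-[(tert-butyldimethylsilyl)oxy]-2-methylpent-2-enal | C[C@H](O[Si](C)(C)C(C)(C)C)/C=C(\C)C=O | intermediate
5 | tert-butyldimethyl{[(2S,3E)-4-methylhexa-3,5-dien-2-yl]oxy}silane | C[C@H](O[Si](C)(C)C(C)(C)C)/C=C(\C)C=C | intermediate
6 | (2S,3E)-4-methylhexa-3,5-dien-2-ol | C[C@H](O)/C=C(\C)C=C | intermediate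
7 | prop-2-ynoic acid (propiolic acid) | C#CC(=O)O | starting material
8 | (2S,3E)-4-methylhexa-3,5-dien-2-yl prop-2-ynoate | C#CC(=O)O[C@@H](C)/C=C(\C)C=C | intermediate
9 | (3S,3aR)-3,4-dimethyl-3a,6-dihydro-2-benzofuran-1(3H)-one | C[C@@H]1OC(=O)C2=CCC=C(C)[C@@H]12 | intermediate
10 | (3S,3aR,4R)-3,4-dimethyl-3a,4,5,6-tetrahydro-2-benzofuran-1(3H)-one | C[C@@H]1OC(=O)C2=CCC[C@@H](C)[C@@H]12 | intermediate
11 | phloroglucinol (benzene-1,3,5-triol) | Oc1cc(O)cc(O)c1 | starting material
12 | ethyl 2-methyl-3-oxobutanoate (ethyl 2-methylacetoacetate) | CCOC(=O)C(C)C(C)=O | starting material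
13 | 5,7-dihydroxy-3,4-dimethyl-2H-chromen-2-one | Cc1c(C)c2c(O)cc(O)cc2oc1=O | intermediate
14 | 5-hydroxy-7-(methoxymethoxy)-3,4-dimethyl-2H-chromen-2-one | COCOc1cc(O)c2c(C)c(C)c(=O)oc2c1 | intermediate
15 | 7-(methoxymethoxy)-3,4-dimethyl-5-[(2-methylbut-3-en-2-yl)oxy]-2H-chromen-2-one | COCOc1cc(OC(C)(C)C=C)c2c(C)c(C)c(=O)oc2c1 | intermediate
16 | 8-iodo-7-(methoxymethoxy)-3,4-dimethyl-5-[(2-methylbut-3-en-2-yl)oxy]-2H-chromen-2-one | COCOc1cc(OC(C)(C)C=C)c2c(C)c(C)c(=O)oc2c1I | intermediate
17 | 8-iodo-7-(methoxymethoxy)-3,4-dimethyl-6-(3-methylbut-2-en-1-yl)-2H-chromene-2,5(6H)-dione (Claisen dienone, racemic at C6, not isolated) | COCOC1=C(I)C2=C(C(C)=C(C)C(=O)O2)C(=O)C1CC=C(C)C | intermediate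
18 | 5-hydroxy-8-iodo-7-(methoxymethoxy)-3,4-dimethyl-6-(3-methylbut-2-en-1-yl)-2H-chromen-2-one | COCOc1c(CC=C(C)C)c(O)c2c(C)c(C)c(=O)oc2c1I | intermediate
19 | 8-iodo-5-methoxy-7-(methoxymethoxy)-3,4-dimethyl-6-(3-methylbut-2-en-1-yl)-2H-chromen-2-one | COCOc1c(CC=C(C)C)c(OC)c2c(C)c(C)c(=O)oc2c1I | intermediate
20 | [5-methoxy-7-(methoxymethoxy)-3,4-dimethyl-6-(3-methylbut-2-en-1-yl)-2-oxo-2H-chromen-8-yl]magnesium chloride (not isolated) | COCOc1c(CC=C(C)C)c(OC)c2c(C)c(C)c(=O)oc2c1[Mg]Cl | intermediate
21 | 8-{[(5R,6R)-6-[(1S)-1-hydroxyethyl]-5-methylcyclohex-1-en-1-yl]carbonyl}-5-methoxy-7-(methoxymethoxy)-3,4-dimethyl-6-(3-methylbut-2-en-1-yl)-2H-chromen-2-one | COCOc1c(CC=C(C)C)c(OC)c2c(C)c(C)c(=O)oc2c1C(=O)C1=CCC[C@@H](C)[C@H]1[C@H](C)O | intermediate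
22 | 7-hydroxy-8-{[(5R,6R)-6-[(1S)-1-hydroxyethyl]-5-methylcyclohex-1-en-1-yl]carbonyl}-5-methoxy-3,4-dimethyl-6-(3-methylbut-2-en-1-yl)-2H-chromen-2-one | COc1c(CC=C(C)C)c(O)c(C(=O)C2=CCC[C@@H](C)[C@H]2[C@H](C)O)c2oc(=O)c(C)c(C)c12 | target

**Count**
Total steps: 16. Longest linear sequence: 10 steps (steps 1–8, 15, 16, from ethyl (S)-lactate); the arene branch is steps 9–14.

**Steps most likely to fail**

Step 15 (aryl–acyl coupling). Acyl substitution at the hindered, doubly ortho-oxygenated arylmagnesium may be slower than proton abstraction from C3′ of the enoate, conjugate addition at C2′, or attack of 20 on the coumarin carbonyl of a second molecule. The fallback sets out from 10 (with 19) and returns at 21; it lowers the electrophile to the aldehyde oxidation level. Lactone 10 is reduced with i-Bu2AlH (CH2Cl2, −78 °C) to the lactol (3S,3aR,4R)-3,4-dimethyl-1,3,3a,4,5,6-hexahydro-2-benzofuran-1-ol F1. The lactol is deprotonated with one equivalent of i-PrMgCl, and arylmagnesium 20, made from 19 as in step 15, adds to the open-chain enal that is in equilibrium with the magnesium lactolate. This should give the diol 8-{hydroxy[(5R,6R)-6-[(1S)-1-hydroxyethyl]-5-methylcyclohex-1-en-1-yl]methyl}-5-methoxy-7-(methoxymethoxy)-3,4-dimethyl-6-(3-methylbut-2-en-1-yl)-2H-chromen-2-one F2 as a mixture of epimers at the new carbinol. MnO2 in CH2Cl2 should then oxidise only the carbinol that is both benzylic and allylic, leaving the C7′ alcohol, to give 21.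

Step 8 (hydrogenation). The conjugated C1′=C2′ alkene may be reduced as well, hydrogen may be delivered from the lactone face, or the 1,4-diene may lose H2 to the aromatic phthalide on the metal.

Step 11 (tertiary O-allylation). The hindered C5 phenoxide may attack the unsubstituted terminus of the π-allyl complex, giving the linear prenyl ether, which would deliver the wrong chain in step 13, or alkylation may stall. The fallback sets out from 14 and returns at 15. Copper-catalysed propargylation with 3-chloro-3-methylbut-1-yne (CuCl2 cat., DBU, MeCN, 0 °C) runs through a copper allenylidene and can only give the tertiary ether, 7-(methoxymethoxy)-3,4-dimethyl-5-[(2-methylbut-3-yn-2-yl)oxy]-2H-chromen-2-one F3. Semi-hydrogenation over Pd/CaCO3 poisoned with Pb(OAc)2 and quinoline (H2, EtOAc) then gives 15.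

**Further compounds**
F1 | step 15 | (3S,3aR,4R)-3,4-dimethyl-1,3,3a,4,5,6-hexahydro-2-benzofuran-1-ol (both anomers) | C[C@@H]1OC(O)C2=CCC[C@@H](C)[C@@H]12
F2 | step 15 | 8-{hydroxy[(5R,6R)-6-[(1S)-1-hydroxyethyl]-5-methylcyclohex-1-en-1-yl]methyl}-5-methoxy-7-(methoxymethoxy)-3,4-dimethyl-6-(3-methylbut-2-en-1-yl)-2H-chromen-2-one | COCOc1c(CC=C(C)C)c(OC)c2c(C)c(C)c(=O)oc2c1C(O)C1=CCC[C@@H](C)[C@H]1[C@H](C)O
F3 | step 11 | 7-(methoxymethoxy)-3,4-dimethyl-5-[(2-methylbut-3-yn-2-yl)oxy]-2H-chromen-2-one | COCOc1cc(OC(C)(C)C#C)c2c(C)c(C)c(=O)oc2c1
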